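**Retrosynthetic overview**
- The ester bond is cut last: a protected labdane alcohol (free C19–OH, diol as acetonide, diene in place) and silyl-protected (Z)-4-hydroxycinnamic acid, two fragments of comparable size, are joined by esterification and then unmasked.
- The diene is attached at C12 by copper-catalysed coupling of a primary iodide with buta-1,3-dien-2-ylmagnesium chloride; the 7α,8α-diol comes from OsO4 on a C7=C8 alkene.
- Ring A and then ring B are closed in one radical cascade of an acyclic 2-methyl-3-oxo ester dienyl sulfone that carries an 8-phenylmenthyl ester; loss of the sulfonyl group places the C7=C8 alkene.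
- The acyclic precursor is cut at C6–C7 into a keto ester allylic chloride (from methyl acetoacetate, MeI and 2-methyl-2-vinyloxirane) and an allylic sulfone (from 4-methylpent-3-en-1-ol).
- The (Z)-acid comes from 4-iodophenol and propiolic acid by Sonogashira coupling and semihydrogenation.

Assumption: the (−)-8-phenylmenthyl ester steers the radical cascade to the 5α-H, 10β-methyl series, as it does in closely related aryl-terminated keto ester cyclisations; if the opposite sense were found, (+)-8-phenylmenthol would be used in step 6 and nothing else would change.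

Labdane numbering is used for the bicyclic compounds. All have 5α-H, 9α-H and 10β-CH3, and C19 is the β (axial) carbon on C4. "8-Phenylmenthyl" means (1R,2S,5R)-5-methyl-2-(2-phenylpropan-2-yl)cyclohexyl.

**Step 1**
Reactants: 1 4-methylpent-3-en-1-ol
Product: 2 5-chloro-2-methylpent-2-ene
Conditions: PPh3, CCl4, CH2Cl2, 0 °C→rt
Reagents that add atoms: carbon tetrachloride, ClC(Cl)(Cl)Cl
Why: Appel chlorination turns the primary alcohol into the chloride under neutral conditions that leave the trisubstituted alkene alone, and no stereocentre is formed.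

**Step 2**
Reactants: 2 5-chloro-2-methylpent-2-ene
Product: 3 (2E)-5-chloro-2-methylpent-2-en-1-ol
Conditions: SeO2 (0.3 equiv), t-BuOOH, salicylic acid (cat.), CH2Cl2, rt
Reagents that add atoms: tert-butyl hydroperoxide, CC(C)(C)OO
Why: SeO2-catalysed allylic oxidation (ene reaction then [2,3]-sigmatropic shift) attacks the methyl group trans to the chain at the more substituted alkene end, which fixes the E geometry of the allylic alcohol.

**Step 3**
Reactants: 3 (2E)-5-chloro-2-methylpent-2-en-1-ol
Product: 4 (2E)-1-bromo-5-chloro-2-methylpent-2-ene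
Conditions: CBr4, PPh3, CH2Cl2, 0 °C
Reagents that add atoms: carbon tetrabromide, BrC(Br)(Br)Br
Why: Appel bromination of a primary allylic alcohol is a direct SN2 displacement without allylic transposition, so the E alkene is kept.

**Step 4**
Reactants: 4 (2E)-1-bromo-5-chloro-2-methylpent-2-ene
Product: 5 {[(2E)-5-chloro-2-methylpent-2-en-1-yl]sulfonyl}benzene
Conditions: PhSO2Na, DMF, rt
Reagents that add atoms: sodium benzenesulfinate, [Na+].[O-]S(=O)c1ccccc1
Why: S-alkylation of the sulfinate (SN2) is far faster at the allylic bromide than at the primary chloride, giving the allyl sulfone with the E alkene intact.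

**Step 5**
Reactants: 6 methyl 3-oxobutanoate
Product: 7 methyl 2-methyl-3-oxobutanoate (racemic)
Conditions: MeI, K2CO3, acetone, reflux
Reagents that add atoms: iodomethane, CI
Why: C-alkylation of the stabilised acetoacetate enolate installs the carbon that becomes C18, and the new stereocentre does not matter because it is planarised in step 11.

**Step 6**
Reactants: 7 methyl 2-methyl-3-oxobutanoate
Product: 8 8-phenylmenthyl 2-methyl-3-oxobutanoate (epimers at the acyl C2)
Conditions: (−)-8-phenylmenthol, DMAP (0.3 equiv), 4 Å MS, toluene, reflux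
Reagents that add atoms: (1R,2S,5R)-5-methyl-2-(2-phenylpropan-2-yl)cyclohexan-1-ol ((−)-8-phenylmenthol, recoverable auxiliary), O[C@@H]1C[C@H](C)CC[C@H]1C(C)(C)c2ccccc2
Why: DMAP-catalysed transesterification of an enolisable β-keto ester (through the acylketene) attaches the chiral auxiliary and is driven by removal of methanol.

**Step 7**
Reactants: 9 2-methyl-2-vinyloxirane (racemic)
Product: 10 (2E)-4-chloro-2-methylbut-2-en-1-ol
Conditions: TiCl4, CH2Cl2, −90 °C; aqueous work-up
Reagents that add atoms: titanium tetrachloride, Cl[Ti](Cl)(Cl)Cl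
Why: Lewis-acid activation of the vinyl oxirane and SN2′ delivery of chloride to the vinyl terminus gives the 1,4-chlorohydrin with the E alkene.

**Step 8**
Reactants: 10 (2E)-4-chloro-2-methylbut-2-en-1-ol
Product: 11 (2E)-1-bromo-4-chloro-2-methylbut-2-ene
Conditions: CBr4, PPh3, CH2Cl2, 0 °C
Reagents that add atoms: carbon tetrabromide, BrC(Br)(Br)Br
Why: Appel bromination (SN2 at the primary allylic carbon) gives a dihalide whose two ends differ clearly in leaving-group ability, with the E alkene kept.

**Step 9**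
Reactants: 8 8-phenylmenthyl 2-methyl-3-oxobutanoate; 11 (2E)-1-bromo-4-chloro-2-methylbut-2-ene
Product: 13 8-phenylmenthyl (6E)-8-chloro-2,6-dimethyl-3-oxooct-6-enoate, via dianion 12 (not isolated)
Conditions: NaH, THF, 0 °C; n-BuLi, 0 °C; then 11, −78→−20 °C; 1 M HCl
Reagents that add atoms: none
Why: Huckin–Weiler γ-alkylation of the acetoacetate dianion at its terminal carbon is an SN2 reaction that selects the allylic bromide over the allylic chloride and does not touch the E alkene.

**Step 10**
Reactants: 5 {[(2E)-5-chloro-2-methylpent-2-en-1-yl]sulfonyl}benzene; 13 8-phenylmenthyl (6E)-8-chloro-2,6-dimethyl-3-oxooct-6-enoate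
Product: 16 8-phenylmenthyl (6E,10E)-9-(benzenesulfonyl)-13-chloro-2,6,10-trimethyl-3-oxotrideca-6,10-dienoate, via lithiated sulfone 14 (not isolated), via sodium enolate 15 (not isolated)
Conditions: 5: n-BuLi, THF, −78 °C; 13: NaH, THF, 0 °C; combine at −78 °C, DMPU, →−20 °C; 1 M HCl
Reagents that add atoms: none
Why: α-Alkylation of the sulfone-stabilised allylic carbanion (SN2 on the primary allylic chloride) forms the C6–C7 bond while the β-keto ester is masked as its unreactive sodium enolate, and the new sulfone-bearing centre is formed as a mixture that becomes sp2 in step 11.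

**Step 11**
Reactants: 16 8-phenylmenthyl (6E,10E)-9-(benzenesulfonyl)-13-chloro-2,6,10-trimethyl-3-oxotrideca-6,10-dienoate
Product: 17 8-phenylmenthyl 12-chloro-3-oxo-13,14,15,16-tetranorlabd-7-en-19-oate
Conditions: Mn(OAc)3·2H2O (2.2 equiv), degassed AcOH, 25→45 °C
Reagents that add atoms: none
Why: Trivalent manganese oxidises the keto ester to its α-radical, which closes ring A and then ring B by two 6-endo additions through chair-like transition states (the E alkenes give the trans fusion with 5α-H, 10β-methyl and the equatorial 9β side chain, the ester ends up axial at C4, and the phenyl group of the auxiliary shields one face to set the absolute configuration), after which the C8 radical expels the β-sulfonyl radical to place the alkene at C7=C8 (oxidative free-radical polyene cyclisation ended by β-fragmentation).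

**Step 12**
Reactants: 17 8-phenylmenthyl 12-chloro-3-oxo-13,14,15,16-tetranorlabd-7-en-19-oate
Product: 18 8-phenylmenthyl 12-chloro-3-[2-(4-methylbenzenesulfonyl)hydrazinylidene]-13,14,15,16-tetranorlabd-7-en-19-oate
Conditions: TsNHNH2, AcOH (cat.), EtOH, 70 °C
Reagents that add atoms: 4-methylbenzenesulfonohydrazide, Cc1ccc(cc1)S(=O)(=O)NN
Why: Acid-catalysed hydrazone condensation at the only ketone avoids basic conditions that could open the non-enolisable β-keto ester by retro-Claisen cleavage.

**Step 13**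
Reactants: 18 the tosylhydrazone of 17
Product: 19 8-phenylmenthyl 12-chloro-13,14,15,16-tetranorlabd-7-en-19-oate
Conditions: catecholborane, CHCl3, 0 °C; then NaOAc·3H2O, reflux
Reagents that add atoms: none
Why: Kabalka reduction of the tosylhydrazone (hydroboration of C=N, then loss of sulfinate and N2 from the diazene) turns C3 into CH2 without touching the hindered ester, the isolated alkene or the alkyl chloride.

**Step 14**
Reactants: 19 8-phenylmenthyl 12-chloro-13,14,15,16-tetranorlabd-7-en-19-oate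
Product: 20 8-phenylmenthyl 12-chloro-7α,8α-dihydroxy-13,14,15,16-tetranorlabdan-19-oate
Conditions: OsO4 (5 mol%), NMO, acetone/H2O, rt
Reagents that add atoms: N-methylmorpholine N-oxide, C[N+]1([O-])CCOCC1; water, O
Why: Upjohn dihydroxylation adds both oxygens syn from the α face, opposite the axial C10 methyl, which sets C7 (7α-OH) and C8 (8α-OH, 8β-methyl).

**Step 15**
Reactants: 20 the 7α,8α-diol
Product: 21 8-phenylmenthyl 12-chloro-7α,8α-(isopropylidenedioxy)-13,14,15,16-tetranorlabdan-19-oate
Conditions: 2,2-dimethoxypropane, PPTS (cat.), CH2Cl2, rt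
Reagents that add atoms: 2,2-dimethoxypropane, COC(C)(C)OC
Why: Acid-catalysed transketalisation closes the five-membered acetonide on the cis diol, masking both hydroxyls for the organometallic, hydride and acylation steps.

**Step 16**
Reactants: 21 the acetonide chloride
Product: 22 8-phenylmenthyl 12-iodo-7α,8α-(isopropylidenedioxy)-13,14,15,16-tetranorlabdan-19-oate
Conditions: NaI, NaHCO3 (cat.), butan-2-one, 80 °C
Reagents that add atoms: sodium iodide, [Na+].[I-]
Why: Finkelstein exchange (SN2 at the unhindered primary carbon, driven by precipitation of NaCl) gives the iodide needed for the coupling.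

**Step 17**
Reactants: 23 2-chlorobuta-1,3-diene (chloroprene)
Product: 24 buta-1,3-dien-2-ylmagnesium chloride (THF solution)
Conditions: Mg turnings, ZnCl2 (cat.), 1,2-dibromoethane (cat.), THF, 60 °C
Reagents that add atoms: magnesium, [Mg]
Why: Grignard formation by magnesium insertion into the vinylic C–Cl bond, helped by catalytic ZnCl2, gives the dienyl nucleophile.

**Step 18**
Reactants: 22 the acetonide iodide; 24 buta-1,3-dien-2-ylmagnesium chloride
Product: 25 8-phenylmenthyl 7α,8α-(isopropylidenedioxy)labda-13(16),14-dien-19-oate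
Conditions: Li2CuCl4 (5 mol%), THF, −10→20 °C
Reagents that add atoms: none
Why: Kochi-type copper-catalysed cross-coupling of the primary iodide with the alkenyl Grignard reagent forms the C12–C13 bond and delivers the 2-substituted butadiene, while the very hindered ester and the acetonide are inert.

**Step 19**
Reactants: 25 the diene ester
Product: 26 7α,8α-(isopropylidenedioxy)labda-13(16),14-dien-19-ol
Conditions: LiAlH4, THF, 0 °C→reflux; aqueous work-up
Reagents that add atoms: none
Why: Hydride reduction of the ester gives the C19 primary alcohol and releases the auxiliary for recovery, and the unactivated diene and the acetonide do not react with LiAlH4.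

**Step 20**
Reactants: 27 4-iodophenol
Product: 28 (4-iodophenoxy)tri(propan-2-yl)silane
Conditions: TIPSCl, imidazole, DMF, rt
Reagents that add atoms: chlorotri(propan-2-yl)silane, CC(C)[Si](Cl)(C(C)C)C(C)C
Why: Silylation of the phenol gives a base-tolerant aryl silyl ether that survives the amidine base of the next step and is removed by fluoride at the end.

**Step 21**
Reactants: 28 (4-iodophenoxy)tri(propan-2-yl)silane; 29 prop-2-ynoic acid
Product: 30 3-{4-[tri(propan-2-yl)silyloxy]phenyl}prop-2-ynoic acid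
Conditions: Pd(PPh3)4 (2.5 mol%), DBU (2.4 equiv), DMSO, 35 °C; dilute HCl
Reagents that add atoms: none
Why: Copper-free Sonogashira coupling (oxidative addition of the aryl iodide to zerovalent palladium, then coupling with the propiolate) gives the arylpropiolic acid at a temperature too low for decarboxylation.

**Step 22**
Reactants: 30 the arylpropiolic acid
Product: 31 (2Z)-3-{4-[tri(propan-2-yl)silyloxy]phenyl}prop-2-enoic acid
Conditions: H2 (1 atm), Pd/CaCO3 poisoned with Pb(OAc)2 (Lindlar catalyst), quinoline, EtOAc, rt, dark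
Reagents that add atoms: none
Why: Lindlar semihydrogenation adds H2 syn across the alkyne on the poisoned palladium surface and stops at the alkene, which sets the Z geometry.

**Step 23**
Reactants: 26 7α,8α-(isopropylidenedioxy)labda-13(16),14-dien-19-ol; 31 the (Z)-acid
Product: 32 7α,8α-(isopropylidenedioxy)labda-13(16),14-dien-19-yl (2Z)-3-{4-[tri(propan-2-yl)silyloxy]phenyl}prop-2-enoate
Conditions: EDC·HCl, DMAP, CH2Cl2, 0 °C→rt, dark
Reagents that add atoms: none
Why: Steglich esterification (carbodiimide activation with DMAP acyl transfer) joins the two fragments at the only free hydroxyl, and low temperature with exclusion of light is used to keep the Z alkene.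

**Step 24**
Reactants: 32 the coupled ester
Product: 33 7α,8α-dihydroxylabda-13(16),14-dien-19-yl (2Z)-3-{4-[tri(propan-2-yl)silyloxy]phenyl}prop-2-enoate
Conditions: AcOH/H2O/THF (3:1:1), 45 °C, dark
Reagents that add atoms: none
Why: Mild acid-catalysed acetal hydrolysis frees the cis diol under conditions too weak to hydrate the diene, ionise the tertiary alcohol or cleave the aryl silyl ether.

**Step 25**
Reactants: 33 the silyl-protected diol ester
Product: 34 7α,8α-dihydroxylabda-13(16),14-dien-19-yl (2Z)-3-(4-hydroxyphenyl)prop-2-enoate (CNP0254560.1)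
Conditions: HF·pyridine, pyridine, THF, 0 °C, dark
Reagents that add atoms: none
Why: Fluoride-driven desilylation under buffered, non-basic conditions frees the phenol without forming a phenoxide, so the Z cinnamate is not isomerised.

**Compound list**
1 | 4-methylpent-3-en-1-ol | CC(C)=CCCO | starting material
2 | 5-chloro-2-methylpent-2-ene | CC(C)=CCCCl | intermediate
3 | (2E)-5-chloro-2-methylpent-2-en-1-ol | OC/C(C)=C/CCCl | intermediate
4 | (2E)-1-bromo-5-chloro-2-methylpent-2-ene | BrC/C(C)=C/CCCl | intermediate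
5 | {[(2E)-5-chloro-2-methylpent-2-en-1-yl]sulfonyl}benzene | ClCC/C=C(\C)CS(=O)(=O)c1ccccc1 | intermediate
6 | methyl 3-oxobutanoate | COC(=O)CC(C)=O | starting material
7 | methyl 2-methyl-3-oxobutanoate (racemic) | COC(=O)C(C)C(C)=O | intermediate
8 | 8-phenylmenthyl 2-methyl-3-oxobutanoate (epimers at acyl C2) | CC(=O)C(C)C(=O)O[C@@H]1C[C@H](C)CC[C@H]1C(C)(C)c2ccccc2 | intermediate
9 | 2-methyl-2-vinyloxirane (racemic) | C=CC1(C)CO1 | starting material
10 | (2E)-4-chloro-2-methylbut-2-en-1-ol | OC/C(C)=C/CCl | intermediate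
11 | (2E)-1-bromo-4-chloro-2-methylbut-2-ene | BrC/C(C)=C/CCl | intermediate
12 | sodium lithium dienolate (dianion) of 8 | [Na+].[Li+].C=C([O-])C(C)=C([O-])O[C@@H]1C[C@H](C)CC[C@H]1C(C)(C)c2ccccc2 | intermediate
13 | 8-phenylmenthyl (6E)-8-chloro-2,6-dimethyl-3-oxooct-6-enoate (epimers at C2) | ClC/C=C(\C)CCC(=O)C(C)C(=O)O[C@@H]1C[C@H](C)CC[C@H]1C(C)(C)c2ccccc2 | intermediate
14 | lithium salt of 5 deprotonated α to sulfur | [Li+].ClCC/C=C(\C)[CH-]S(=O)(=O)c1ccccc1 | intermediate
15 | sodium enolate of 13 | [Na+].ClC/C=C(\C)CCC([O-])=C(C)C(=O)O[C@@H]1C[C@H](C)CC[C@H]1C(C)(C)c2ccccc2 | intermediate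
16 | 8-phenylmenthyl (6E,10E)-9-(benzenesulfonyl)-13-chloro-2,6,10-trimethyl-3-oxotrideca-6,10-dienoate (mixture at C2 and C9) | ClCC/C=C(\C)C(S(=O)(=O)c1ccccc1)C/C=C(\C)CCC(=O)C(C)C(=O)O[C@@H]2C[C@H](C)CC[C@H]2C(C)(C)c3ccccc3 | intermediate
17 | 8-phenylmenthyl 12-chloro-3-oxo-13,14,15,16-tetranorlabd-7-en-19-oate | ClCC[C@H]1C(C)=CC[C@H]2[C@@](C)(C(=O)O[C@@H]3C[C@H](C)CC[C@H]3C(C)(C)c4ccccc4)C(=O)CC[C@@]21C | intermediate
18 | 8-phenylmenthyl 12-chloro-3-[2-(4-methylbenzenesulfonyl)hydrazinylidene]-13,14,15,16-tetranorlabd-7-en-19-oate | ClCC[C@H]1C(C)=CC[C@H]2[C@@](C)(C(=O)O[C@@H]3C[C@H](C)CC[C@H]3C(C)(C)c4ccccc4)C(=NNS(=O)(=O)c5ccc(C)cc5)CC[C@@]21C | intermediate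
19 | 8-phenylmenthyl 12-chloro-13,14,15,16-tetranorlabd-7-en-19-oate | ClCC[C@H]1C(C)=CC[C@H]2[C@@](C)(C(=O)O[C@@H]3C[C@H](C)CC[C@H]3C(C)(C)c4ccccc4)CCC[C@@]21C | intermediate
20 | 8-phenylmenthyl 12-chloro-7α,8α-dihydroxy-13,14,15,16-tetranorlabdan-19-oate | ClCC[C@H]1[C@](C)(O)[C@H](O)C[C@H]2[C@@](C)(C(=O)O[C@@H]3C[C@H](C)CC[C@H]3C(C)(C)c4ccccc4)CCC[C@@]21C | intermediate
21 | 8-phenylmenthyl 12-chloro-7α,8α-(isopropylidenedioxy)-13,14,15,16-tetranorlabdan-19-oate | ClCC[C@H]1[C@]2(C)OC(C)(C)O[C@@H]2C[C@H]3[C@@](C)(C(=O)O[C@@H]4C[C@H](C)CC[C@H]4C(C)(C)c5ccccc5)CCC[C@@]31C | intermediate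
22 | 8-phenylmenthyl 12-iodo-7α,8α-(isopropylidenedioxy)-13,14,15,16-tetranorlabdan-19-oate | ICC[C@H]1[C@]2(C)OC(C)(C)O[C@@H]2C[C@H]3[C@@](C)(C(=O)O[C@@H]4C[C@H](C)CC[C@H]4C(C)(C)c5ccccc5)CCC[C@@]31C | intermediate
23 | 2-chlorobuta-1,3-diene | C=CC(Cl)=C | starting material
24 | buta-1,3-dien-2-ylmagnesium chloride | C=CC(=C)[Mg]Cl | intermediate
25 | 8-phenylmenthyl 7α,8α-(isopropylidenedioxy)labda-13(16),14-dien-19-oate | C=CC(=C)CC[C@H]1[C@]2(C)OC(C)(C)O[C@@H]2C[C@H]3[C@@](C)(C(=O)O[C@@H]4C[C@H](C)CC[C@H]4C(C)(C)c5ccccc5)CCC[C@@]31C | intermediate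
26 | 7α,8α-(isopropylidenedioxy)labda-13(16),14-dien-19-ol | C=CC(=C)CC[C@H]1[C@]2(C)OC(C)(C)O[C@@H]2C[C@H]3[C@@](C)(CO)CCC[C@@]31C | intermediate
27 | 4-iodophenol | Oc1ccc(I)cc1 | starting material
28 | (4-iodophenoxy)tri(propan-2-yl)silane | CC(C)[Si](Oc1ccc(I)cc1)(C(C)C)C(C)C | intermediate
29 | prop-2-ynoic acid | C#CC(=O)O | starting material
30 | 3-{4-[tri(propan-2-yl)silyloxy]phenyl}prop-2-ynoic acid | OC(=O)C#Cc1ccc(O[Si](C(C)C)(C(C)C)C(C)C)cc1 | intermediate
31 | (2Z)-3-{4-[tri(propan-2-yl)silyloxy]phenyl}prop-2-enoic acid | OC(=O)/C=C\c1ccc(O[Si](C(C)C)(C(C)C)C(C)C)cc1 | intermediate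
32 | 7α,8α-(isopropylidenedioxy)labda-13(16),14-dien-19-yl (2Z)-3-{4-[tri(propan-2-yl)silyloxy]phenyl}prop-2-enoate | C=CC(=C)CC[C@H]1[C@]2(C)OC(C)(C)O[C@@H]2C[C@H]3[C@@](C)(COC(=O)/C=C\c4ccc(O[Si](C(C)C)(C(C)C)C(C)C)cc4)CCC[C@@]31C | intermediate
33 | 7α,8α-dihydroxylabda-13(16),14-dien-19-yl (2Z)-3-{4-[tri(propan-2-yl)silyloxy]phenyl}prop-2-enoate | C=CC(=C)CC[C@H]1[C@](C)(O)[C@H](O)C[C@H]2[C@@](C)(COC(=O)/C=C\c3ccc(O[Si](C(C)C)(C(C)C)C(C)C)cc3)CCC[C@@]21C | intermediate
34 | 7α,8α-dihydroxylabda-13(16),14-dien-19-yl (2Z)-3-(4-hydroxyphenyl)prop-2-enoate | C=CC(=C)CC[C@H]1[C@](C)(O)[C@H](O)C[C@H]2[C@@](C)(COC(=O)/C=C\c3ccc(O)cc3)CCC[C@@]21C | target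

**Step count**
Total: 25 steps. Longest linear sequence: 16 steps (1–4, 10–16, 18, 19, 23–25).

**Steps most likely to fail, with fallbacks**

Step 10 (sulfone alkylation beside an enolate-masked keto ester). The fallback sets out from 10 and 5 and comes back at 16, forming the C6–C7 bond before the keto ester is present. Alcohol 10 is silylated (TBSCl, imidazole) to tert-butyl{[(2E)-4-chloro-2-methylbut-2-en-1-yl]oxy}dimethylsilane F1, which has no acidic carbonyl group. F1 alkylates lithiated 5 (n-BuLi, THF/DMPU, −78 °C) to give tert-butyl{[(2E,6E)-5-(benzenesulfonyl)-9-chloro-2,6-dimethylnona-2,6-dien-1-yl]oxy}dimethylsilane F2. TBAF then gives (2E,6E)-5-(benzenesulfonyl)-9-chloro-2,6-dimethylnona-2,6-dien-1-ol F3, and CBr4/PPh3 gives {[(3E,7E)-9-bromo-1-chloro-4,8-dimethylnona-3,7-dien-5-yl]sulfonyl}benzene F4. Inverse addition of F4 to an excess of dianion 12 (made from 8) at −78 °C gives 16.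

Step 11 (oxidative radical cascade ended by sulfonyl loss; yield and auxiliary control). The fallback sets out from 16 and comes back at 17, generating the radical by halogen-atom transfer instead of oxidation. The sodium enolate of 16 (NaH, THF) is brominated with NBS at −78 °C to 8-phenylmenthyl (6E,10E)-9-(benzenesulfonyl)-2-bromo-13-chloro-2,6,10-trimethyl-3-oxotrideca-6,10-dienoate F5. Et3B with a trace of air (toluene, −40 °C) then starts a chain: an ethyl radical abstracts bromine, the same two 6-endo ring closures follow, and the expelled sulfonyl radical is taken up by Et3B, which releases the next ethyl radical. Mg(ClO4)2 or Yb(OTf)3 can be added to rigidify the keto ester and sharpen facial control.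

Step 23 (esterification of a hindered neopentyl alcohol with a Z acid that can isomerise). The fallback sets out from 26 and 28 and comes back at 32, building the Z alkene on the ester. Alcohol 26 is acylated with bromoacetyl bromide and pyridine to 7α,8α-(isopropylidenedioxy)labda-13(16),14-dien-19-yl bromoacetate F6. Diphenyl phosphite and Et3N (Michaelis–Becker reaction) convert it into 7α,8α-(isopropylidenedioxy)labda-13(16),14-dien-19-yl (diphenoxyphosphoryl)acetate F7. Iodine–magnesium exchange on 28 with i-PrMgCl·LiCl followed by DMF gives 4-[tri(propan-2-yl)silyloxy]benzaldehyde F8. An Ando-type Z-selective Horner–Wadsworth–Emmons reaction of F7 with F8 (NaH, THF, −78 °C) gives 32.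

**Further compounds**
F1 | step 10 | tert-butyl{[(2E)-4-chloro-2-methylbut-2-en-1-yl]oxy}dimethylsilane | CC(C)(C)[Si](C)(C)OC/C(C)=C/CCl
F2 | step 10 | tert-butyl{[(2E,6E)-5-(benzenesulfonyl)-9-chloro-2,6-dimethylnona-2,6-dien-1-yl]oxy}dimethylsilane | CC(C)(C)[Si](C)(C)OC/C(C)=C/CC(S(=O)(=O)c1ccccc1)/C(C)=C/CCCl
F3 | step 10 | (2E,6E)-5-(benzenesulfonyl)-9-chloro-2,6-dimethylnona-2,6-dien-1-ol | OC/C(C)=C/CC(S(=O)(=O)c1ccccc1)/C(C)=C/CCCl
F4 | step 10 | {[(3E,7E)-9-bromo-1-chloro-4,8-dimethylnona-3,7-dien-5-yl]sulfonyl}benzene | BrC/C(C)=C/CC(S(=O)(=O)c1ccccc1)/C(C)=C/CCCl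
F5 | step 11 | 8-phenylmenthyl (6E,10E)-9-(benzenesulfonyl)-2-bromo-13-chloro-2,6,10-trimethyl-3-oxotrideca-6,10-dienoate | ClCC/C=C(\C)C(S(=O)(=O)c1ccccc1)C/C=C(\C)CCC(=O)C(C)(Br)C(=O)O[C@@H]2C[C@H](C)CC[C@H]2C(C)(C)c3ccccc3
F6 | step 23 | 7α,8α-(isopropylidenedioxy)labda-13(16),14-dien-19-yl bromoacetate | C=CC(=C)CC[C@H]1[C@]2(C)OC(C)(C)O[C@@H]2C[C@H]3[C@@](C)(COC(=O)CBr)CCC[C@@]31C
F7 | step 23 | 7α,8α-(isopropylidenedioxy)labda-13(16),14-dien-19-yl (diphenoxyphosphoryl)acetate | C=CC(=C)CC[C@H]1[C@]2(C)OC(C)(C)O[C@@H]2C[C@H]3[C@@](C)(COC(=O)CP(=O)(Oc4ccccc4)Oc5ccccc5)CCC[C@@]31C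
F8 | step 23 | 4-[tri(propan-2-yl)silyloxy]benzaldehyde | O=Cc1ccc(O[Si](C(C)C)(C(C)C)C(C)C)cc1
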